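**Assumption:** (5R)-5-(hydroxymethyl)dihydrofuran-2(3H)-one (the lactone made from D-glutamic acid) and 4-chlorobutanal are taken as catalogue items; the target SMILES is read as (3S,3aS,6aR) with a Z alkene in the N-chain.

## Retrosynthetic overview

1. Target 17 ⇐ 4-hydroxy cycloadduct 15, by radical deoxygenation of the C4 hydroxyl, the stereocentre that steers the ring formation.
2. 15 ⇐ hydroxy nitrone 14 by an intramolecular nitrone–alkene [3+2] cycloaddition; the cyclopentane and the isoxazolidine form together in this single step, the only ring-forming event.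
3. 14 ⇐ lactol 13 (masked 4-hydroxy aldehyde) + N-alkylhydroxylamine 9.
4. 13 and 9 ⇐ two Z-selective Wittig reactions that draw on one batch of ylide 6, with lactone aldehyde 11 (from the (R)-lactone 10) and with 4-chlorobutanal 7.
5. Ylide 6 ⇐ phosphonium salt 5 ⇐ 3-picoline 1 + 1-bromo-8-chlorooctane 2.

## Route

**Step 1**
Reactants: 1 3-methylpyridine (3-picoline); 2 1-bromo-8-chlorooctane
Product: 4 3-(9-chlorononyl)pyridine, via (pyridin-3-ylmethyl)lithium 3 (not isolated)
Conditions: LiN(iPr)2 (1.1 equiv), THF, −78 °C, 1 h; then 2 (1.5 equiv), −78 °C → rt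
Reagents that add atoms: none
Why: Lateral lithiation gives the picolyl anion, which displaces bromide much faster than chloride (SN2 alkylation), so the chain is attached once and the chloride end, too unreactive to self-quaternize the pyridine, survives.

**Step 2**
Reactants: 4 3-(9-chlorononyl)pyridine
Product: 5 triphenyl[9-(pyridin-3-yl)nonyl]phosphonium iodide
Conditions: PPh3 (3 equiv), NaI (1.2 equiv), MeCN, reflux, 48 h
Reagents that add atoms: triphenylphosphine, c1ccc(cc1)P(c1ccccc1)c1ccccc1; sodium iodide (NaI), [Na+].[I-]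
Why: In situ Finkelstein exchange followed by SN2 quaternization of the phosphine, which in excess out-competes the less nucleophilic pyridine nitrogen for the primary halide.

**Step 3**
Reactants: 5 triphenyl[9-(pyridin-3-yl)nonyl]phosphonium iodide
Product: 6 triphenyl[9-(pyridin-3-yl)nonylidene]-λ5-phosphane (phosphonium ylide; THF solution)
Conditions: NaN(SiMe3)2 (0.98 equiv), THF, −78 → 0 °C, 30 min; the orange solution is recooled to −78 °C under argon and divided by cannula into two portions, used the same day in steps 4 and 7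
Reagents that add atoms: none
Why: Deprotonation of the alkylphosphonium salt alpha to phosphorus by a lithium-free amide base gives the non-stabilized ylide, and the slight deficit of base leaves no free amide to epimerize the aldehyde of step 7; one batch serves both Wittig reactions.

**Step 4**
Reactants: 6 triphenyl[9-(pyridin-3-yl)nonylidene]-λ5-phosphane (first portion of the solution from step 3); 7 4-chlorobutanal
Product: 8 3-[(9Z)-13-chlorotridec-9-en-1-yl]pyridine
Conditions: 7 (1.1 equiv) added to 6 in THF, −78 °C → rt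
Reagents that add atoms: none
Why: Wittig olefination of a non-stabilized ylide under lithium-free conditions passes through the kinetically favoured cis-oxaphosphetane and gives the Z-alkene, while the primary chloride is inert to the ylide at low temperature.

**Step 5**
Reactants: 8 3-[(9Z)-13-chlorotridec-9-en-1-yl]pyridine
Product: 9 N-[(4Z)-13-(pyridin-3-yl)tridec-4-en-1-yl]hydroxylamine
Conditions: 50% aq. NH2OH (20 equiv), NaI (0.1 equiv), EtOH, 70 °C; used promptly under argon
Reagents that add atoms: hydroxylamine, NO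
Why: SN2 N-alkylation of hydroxylamine (an alpha-effect nucleophile, nitrogen more nucleophilic than oxygen) with iodide catalysis, the large excess suppressing dialkylation and pyridine quaternization.

**Step 6**
Reactants: 10 (5R)-5-(hydroxymethyl)dihydrofuran-2(3H)-one
Product: 11 (2R)-5-oxotetrahydrofuran-2-carbaldehyde
Conditions: Dess–Martin periodinane (1.2 equiv), CH2Cl2, 0 °C → rt; filtered and used crude at once (run on the day the ylide of step 3 is made)
Reagents that add atoms: none
Why: Dess–Martin oxidation of the primary alcohol is non-basic, so the alpha-oxygenated stereocentre bought in 10 is not epimerized.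

**Step 7**
Reactants: 6 triphenyl[9-(pyridin-3-yl)nonylidene]-λ5-phosphane (second portion of the solution from step 3); 11 (2R)-5-oxotetrahydrofuran-2-carbaldehyde
Product: 12 (5R)-5-[(1Z)-10-(pyridin-3-yl)dec-1-en-1-yl]dihydrofuran-2(3H)-one
Conditions: 6 (0.95 equiv) added slowly to 11 in THF at −78 °C, then → −20 °C
Reagents that add atoms: none
Why: Z-selective Wittig olefination in which the aldehyde reacts far faster than the lactone carbonyl, and slow addition of a slight deficit of amide-free ylide at −78 °C limits enolization, so the (R) centre from 10 is carried through.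

**Step 8**
Reactants: 12 (5R)-5-[(1Z)-10-(pyridin-3-yl)dec-1-en-1-yl]dihydrofuran-2(3H)-one
Product: 13 (5R)-5-[(1Z)-10-(pyridin-3-yl)dec-1-en-1-yl]tetrahydrofuran-2-ol (anomer mixture)
Conditions: iBu2AlH (2.2 equiv; one equivalent is held by the pyridine), CH2Cl2, −78 °C; aqueous KNaC4H4O6 (potassium sodium tartrate) work-up
Reagents that add atoms: none
Why: Partial lactone reduction stops at the tetrahedral aluminium acetal at −78 °C and gives the lactol, a masked 4-hydroxy aldehyde, without touching the C5 stereocentre or the alkene.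

**Step 9**
Reactants: 13 (5R)-5-[(1Z)-10-(pyridin-3-yl)dec-1-en-1-yl]tetrahydrofuran-2-ol; 9 N-[(4Z)-13-(pyridin-3-yl)tridec-4-en-1-yl]hydroxylamine
Product: 15 (3S,3aR,4R,6aR)-3-[8-(pyridin-3-yl)octyl]-1-[(4Z)-13-(pyridin-3-yl)tridec-4-en-1-yl]hexahydro-1H-cyclopenta[c][1,2]oxazol-4-ol, via hydroxy nitrone 14 (not isolated)
Conditions: 9 (1.1 equiv), degassed toluene, 80 °C, 16 h
Reagents that add atoms: none
Why: Condensation of the lactol with the hydroxylamine gives the nitrone, which undergoes intramolecular nitrone–alkene [3+2] cycloaddition: the three-carbon tether enforces the cis ring fusion, the Z-alkene is transferred suprafacially into the cis H-3/H-3a relationship, and A(1,3) strain makes the allylic C–H of the (R)-carbinol eclipse the Z double bond so that the tether reaches only one alkene face, setting C3, C3a and C6a with the hydroxyl on the convex face (80 °C is kept to disfavour the slower cycloaddition onto the N-chain alkene).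

**Step 10**
Reactants: 15 (3S,3aR,4R,6aR)-3-[8-(pyridin-3-yl)octyl]-1-[(4Z)-13-(pyridin-3-yl)tridec-4-en-1-yl]hexahydro-1H-cyclopenta[c][1,2]oxazol-4-ol
Product: 16 O-[(3S,3aR,4R,6aR)-3-[8-(pyridin-3-yl)octyl]-1-[(4Z)-13-(pyridin-3-yl)tridec-4-en-1-yl]hexahydro-1H-cyclopenta[c][1,2]oxazol-4-yl] 1H-imidazole-1-carbothioate
Conditions: 1,1'-thiocarbonyldiimidazole (2 equiv), 4-(dimethylamino)pyridine (0.1 equiv), ClCH2CH2Cl, 70 °C
Reagents that add atoms: 1,1'-thiocarbonyldiimidazole, S=C(n1ccnc1)n1ccnc1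
Why: Thioacylation of the exposed convex-face secondary alcohol gives the Barton–McCombie precursor without an alkylating agent that would quaternize the pyridines; no stereocentre is touched.

**Step 11**
Reactants: 16 O-[(3S,3aR,4R,6aR)-3-[8-(pyridin-3-yl)octyl]-1-[(4Z)-13-(pyridin-3-yl)tridec-4-en-1-yl]hexahydro-1H-cyclopenta[c][1,2]oxazol-4-yl] 1H-imidazole-1-carbothioate
Product: 17 (3S,3aS,6aR)-3-[8-(pyridin-3-yl)octyl]-1-[(4Z)-13-(pyridin-3-yl)tridec-4-en-1-yl]hexahydro-1H-cyclopenta[c][1,2]oxazole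
Conditions: Bu3SnH (2 equiv), azobisisobutyronitrile (0.2 equiv), toluene, 100 °C
Reagents that add atoms: none
Why: Barton–McCombie radical deoxygenation, in which the stannyl radical adds to C=S and the secondary C4 radical takes hydrogen from the stannane; C4 becomes CH2, so the control element disappears while C3, C3a and C6a, the N–O bond and the isolated Z-alkene are left alone.

## Compound list

1 | 3-methylpyridine (3-picoline) | Cc1cccnc1 | starting material
2 | 1-bromo-8-chlorooctane | ClCCCCCCCCBr | starting material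
3 | (pyridin-3-ylmethyl)lithium | [Li]Cc1cccnc1 | intermediate (not isolated)
4 | 3-(9-chlorononyl)pyridine | ClCCCCCCCCCc1cccnc1 | intermediate
5 | triphenyl[9-(pyridin-3-yl)nonyl]phosphonium iodide | [I-].c1ccc(cc1)[P+](c1ccccc1)(c1ccccc1)CCCCCCCCCc1cccnc1 | intermediate
6 | triphenyl[9-(pyridin-3-yl)nonylidene]-λ5-phosphane (phosphonium ylide; THF solution) | c1ccc(cc1)P(c1ccccc1)(c1ccccc1)=CCCCCCCCCc1cccnc1 | intermediate
7 | 4-chlorobutanal | O=CCCCCl | starting material
8 | 3-[(9Z)-13-chlorotridec-9-en-1-yl]pyridine | ClCCC/C=C\CCCCCCCCc1cccnc1 | intermediate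
9 | N-[(4Z)-13-(pyridin-3-yl)tridec-4-en-1-yl]hydroxylamine | ONCCC/C=C\CCCCCCCCc1cccnc1 | intermediate
10 | (5R)-5-(hydroxymethyl)dihydrofuran-2(3H)-one | OC[C@H]1CCC(=O)O1 | starting material
11 | (2R)-5-oxotetrahydrofuran-2-carbaldehyde | O=C[C@H]1CCC(=O)O1 | intermediate
12 | (5R)-5-[(1Z)-10-(pyridin-3-yl)dec-1-en-1-yl]dihydrofuran-2(3H)-one | O=C1CC[C@@H](O1)/C=C\CCCCCCCCc1cccnc1 | intermediate
13 | (5R)-5-[(1Z)-10-(pyridin-3-yl)dec-1-en-1-yl]tetrahydrofuran-2-ol (anomer mixture) | OC1CC[C@@H](O1)/C=C\CCCCCCCCc1cccnc1 | intermediate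
14 | (1Z,4R,5Z)-4-hydroxy-14-(pyridin-3-yl)-N-[(4Z)-13-(pyridin-3-yl)tridec-4-en-1-yl]tetradec-5-en-1-imine N-oxide (hydroxy nitrone) | [O-]/[N+](CCC/C=C\CCCCCCCCc1cccnc1)=C\CC[C@@H](O)/C=C\CCCCCCCCc1cccnc1 | intermediate (not isolated)
15 | (3S,3aR,4R,6aR)-3-[8-(pyridin-3-yl)octyl]-1-[(4Z)-13-(pyridin-3-yl)tridec-4-en-1-yl]hexahydro-1H-cyclopenta[c][1,2]oxazol-4-ol (cis-fused; H-3, H-3a, H-6a all cis; 4-OH cis to H-3a) | C(=C/CCCN1O[C@@H](CCCCCCCCc2cccnc2)[C@H]2[C@H](O)CC[C@H]21)/CCCCCCCCc1cccnc1 | intermediate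
16 | O-[(3S,3aR,4R,6aR)-3-[8-(pyridin-3-yl)octyl]-1-[(4Z)-13-(pyridin-3-yl)tridec-4-en-1-yl]hexahydro-1H-cyclopenta[c][1,2]oxazol-4-yl] 1H-imidazole-1-carbothioate | C(=C/CCCN1O[C@@H](CCCCCCCCc2cccnc2)[C@H]2[C@H](OC(=S)n3ccnc3)CC[C@H]21)/CCCCCCCCc1cccnc1 | intermediate
17 | (3S,3aS,6aR)-3-[8-(pyridin-3-yl)octyl]-1-[(4Z)-13-(pyridin-3-yl)tridec-4-en-1-yl]hexahydro-1H-cyclopenta[c][1,2]oxazole | C(=C/CCCN1O[C@@H](CCCCCCCCc2cccnc2)[C@H]2CCC[C@H]21)/CCCCCCCCc1cccnc1 | target

## Step count and weak points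

Total: 11 steps. Longest linear sequence: 8 steps (1, 2, 3, 7, 8, 9, 10, 11; the branch 1, 2, 3, 4, 5, 9, 10, 11 is equally long).

**Step 5 (direct alkylation of hydroxylamine).** Dialkylation or pyridine quaternization may erode the yield. The fallback sets out from 8 and comes back at 9. Compound 8 is used to N-alkylate tert-butyl N-[(tert-butoxycarbonyl)oxy]carbamate, which can react only once (K2CO3, NaI cat., DMF, 60 °C), giving tert-butyl N-[(tert-butoxycarbonyl)oxy]-N-[(4Z)-13-(pyridin-3-yl)tridec-4-en-1-yl]carbamate F1. Treatment with CF3CO2H in CH2Cl2 (0 °C → rt) and then aqueous NaHCO3 removes both Boc groups and returns to 9.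

**Step 7 (basic ylide on an epimerizable, enolizable lactone aldehyde).** Partial racemization or low yield is possible. The fallback sets out from 11 (and from 1 for the chain) and comes back at 12. The far less basic (iodomethylidene)triphenyl-λ5-phosphane F2, made from (iodomethyl)triphenylphosphonium iodide and NaN(SiMe3)2 (THF/DMPU, −78 °C), converts 11 in a Stork–Zhao olefination into (5R)-5-[(Z)-2-iodoethenyl]dihydrofuran-2(3H)-one F3. In parallel, 1 is lithiated as in step 1 (via 3) and alkylated with 7-bromohept-1-ene to give 3-(oct-7-en-1-yl)pyridine F4. Hydroboration with 9-borabicyclo[3.3.1]nonane (2 equiv, one being held by the pyridine nitrogen; THF, rt) gives 9-[8-(pyridin-3-yl)octyl]-9-borabicyclo[3.3.1]nonane F5, used in solution. B-alkyl Suzuki–Miyaura coupling of F3 with F5 ([1,1'-bis(diphenylphosphino)ferrocene]PdCl2, K3PO4, DMF/THF with a little H2O, rt) proceeds with retention of the Z geometry and comes back to the route at 12.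

**Step 9 (nitrone formation from a lactol and facial control by a free hydroxyl).** The hemiaminal resting state may slow the reaction, or the diastereoselectivity may be modest. The fallback sets out from 12 and comes back at 15. Lactone 12 is opened with MeNH(OMe)·HCl/AlMe3 (CH2Cl2, 0 °C) to (4R,5Z)-4-hydroxy-N-methoxy-N-methyl-14-(pyridin-3-yl)tetradec-5-enamide F6. This is silylated at once (tBuMe2SiCl, imidazole, DMF) to (4R,5Z)-4-[(tert-butyldimethylsilyl)oxy]-N-methoxy-N-methyl-14-(pyridin-3-yl)tetradec-5-enamide F7. Reduction (iBu2AlH, THF, −78 °C) then gives (4R,5Z)-4-[(tert-butyldimethylsilyl)oxy]-14-(pyridin-3-yl)tetradec-5-enal F8. Condensation with 9 (MgSO4, CH2Cl2, rt) gives the open-chain nitrone (1Z,4R,5Z)-4-[(tert-butyldimethylsilyl)oxy]-14-(pyridin-3-yl)-N-[(4Z)-13-(pyridin-3-yl)tridec-4-en-1-yl]tetradec-5-en-1-imine N-oxide F9, which cannot rest as a hemiaminal and carries a bulkier allylic group. Heating (toluene, 80 °C) gives (3S,3aS,4R,6aR)-4-[(tert-butyldimethylsilyl)oxy]-3-[8-(pyridin-3-yl)octyl]-1-[(4Z)-13-(pyridin-3-yl)tridec-4-en-1-yl]hexahydro-1H-cyclopenta[c][1,2]oxazole F10, and Bu4NF (THF, rt) returns to 15.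

## Further compounds

F1 | step 5 | tert-butyl N-[(tert-butoxycarbonyl)oxy]-N-[(4Z)-13-(pyridin-3-yl)tridec-4-en-1-yl]carbamate | CC(C)(C)OC(=O)ON(CCC/C=C\CCCCCCCCc1cccnc1)C(=O)OC(C)(C)C
F2 | step 7 | (iodomethylidene)triphenyl-λ5-phosphane | IC=P(c1ccccc1)(c1ccccc1)c1ccccc1
F3 | step 7 | (5R)-5-[(Z)-2-iodoethenyl]dihydrofuran-2(3H)-one | O=C1CC[C@@H](O1)/C=C\I
F4 | step 7 | 3-(oct-7-en-1-yl)pyridine | C=CCCCCCCc1cccnc1
F5 | step 7 | 9-[8-(pyridin-3-yl)octyl]-9-borabicyclo[3.3.1]nonane | B1(CCCCCCCCc2cccnc2)C2CCCC1CCC2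
F6 | step 9 | (4R,5Z)-4-hydroxy-N-methoxy-N-methyl-14-(pyridin-3-yl)tetradec-5-enamide | CON(C)C(=O)CC[C@@H](O)/C=C\CCCCCCCCc1cccnc1
F7 | step 9 | (4R,5Z)-4-[(tert-butyldimethylsilyl)oxy]-N-methoxy-N-methyl-14-(pyridin-3-yl)tetradec-5-enamide | CON(C)C(=O)CC[C@@H](O[Si](C)(C)C(C)(C)C)/C=C\CCCCCCCCc1cccnc1
F8 | step 9 | (4R,5Z)-4-[(tert-butyldimethylsilyl)oxy]-14-(pyridin-3-yl)tetradec-5-enal | O=CCC[C@@H](O[Si](C)(C)C(C)(C)C)/C=C\CCCCCCCCc1cccnc1
F9 | step 9 | (1Z,4R,5Z)-4-[(tert-butyldimethylsilyl)oxy]-14-(pyridin-3-yl)-N-[(4Z)-13-(pyridin-3-yl)tridec-4-en-1-yl]tetradec-5-en-1-imine N-oxide | [O-]/[N+](CCC/C=C\CCCCCCCCc1cccnc1)=C\CC[C@@H](O[Si](C)(C)C(C)(C)C)/C=C\CCCCCCCCc1cccnc1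
F10 | step 9 | (3S,3aS,4R,6aR)-4-[(tert-butyldimethylsilyl)oxy]-3-[8-(pyridin-3-yl)octyl]-1-[(4Z)-13-(pyridin-3-yl)tridec-4-en-1-yl]hexahydro-1H-cyclopenta[c][1,2]oxazole | C(=C/CCCN1O[C@@H](CCCCCCCCc2cccnc2)[C@H]2[C@H](O[Si](C)(C)C(C)(C)C)CC[C@H]21)/CCCCCCCCc1cccnc1
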